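**Plan**
- Retrosynthesis: remove the acetate; cut the γ-lactone at C6–CH2 (C-alkylation, lactonisation) and C6–C1' (aldol) to reach (S)-4-silyloxycyclohex-2-enone and a geranyl-derived dienal; then cut the enone ring at C2=C3 and C5–C6.
- Enabling feature: in the cyclohexenone ring the C1 carbonyl lies between C2 and C6, so C2–C1(=O)–C6 can be an acyl ylide (C2) whose other α-carbon (C6) carries a temporary tert-butyl ester. C3–C4(O)–C5 maps onto a 2-silyloxyacrolein (C3 = CHO, C5 = β-CH2).
- Forward: an amine-catalysed Michael addition (C5–C6) and intramolecular Wittig (C2=C3) close the carbocycle in one operation; the ester helper is then removed.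
- A boron aldol joins the side chain (C6–C1'); alkylation of the aldolate dianion with methyl bromoacetate makes the quaternary C6 and closes the lactone; desilylation and acetylation finish.
- Stereochemistry: C4 by catalyst-controlled protonation in the key step; C1' relayed from C4 (anti aldol, trans to the silyl ether); C6 relayed from C1' (lithium chelate) and C4 (ring face); 2E from geranyl acetate, 5E from selenoxide syn-elimination.

Key step: step 4

Remark: locants follow the target's enone ring (C1 carbonyl, C2=C3, C4 oxygen-bearing, C5 CH2, C6 spiro); C1' is the lactone carbinol carbon. Compounds 1, 4, 11 and all named reagents are taken as commercial.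

**Route**

Step 1
Reactants: 1 2,2-dimethyl-1,3-dioxan-5-one
Product: 2 2,2-dimethyl-5-[(triisopropylsilyl)oxy]-4H-1,3-dioxine
Conditions: TIPSOTf, Et3N, CH2Cl2, 0 °C to rt
Reagents that add atoms: triisopropylsilyl trifluoromethanesulfonate, CC(C)[Si](C(C)C)(C(C)C)OS(=O)(=O)C(F)(F)F
Why: Soft enolisation and O-silylation of the symmetrical ketone should give the single possible silyl enol ether; no stereocentre is formed.

Step 2
Reactants: 2 2,2-dimethyl-5-[(triisopropylsilyl)oxy]-4H-1,3-dioxine
Product: 3 2-[(triisopropylsilyl)oxy]prop-2-enal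
Conditions: toluene, 110 °C
Reagents that add atoms: none
Why: Retro-hetero-Diels–Alder cycloreversion of the 4H-1,3-dioxine should expel acetone and unveil the 2-silyloxy enal, a known entry to this class of acroleins.

Step 3
Reactants: 4 tert-butyl 4-chloro-3-oxobutanoate
Product: 6 tert-butyl 3-oxo-4-(triphenyl-λ5-phosphanylidene)butanoate, via phosphonium chloride 5 (not isolated)
Conditions: PPh3, toluene, 60 °C; then aq. Na2CO3, CH2Cl2, rt
Reagents that add atoms: triphenylphosphine, c1ccc(cc1)P(c1ccccc1)c1ccccc1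
Why: SN2 displacement of the α-chloro ketone by the phosphine and deprotonation of the most acidic P–CH2–C=O position should give the acyl-stabilised ylide.

Step 4
Reactants: 3 2-[(triisopropylsilyl)oxy]prop-2-enal; 6 tert-butyl 3-oxo-4-(triphenyl-λ5-phosphanylidene)butanoate
Product: 8 tert-butyl (5S)-2-oxo-5-[(triisopropylsilyl)oxy]cyclohex-3-ene-1-carboxylate, via ylide aldehyde 7 (not isolated)
Conditions: 9-amino-9-deoxy-epi-quinine (20 mol %), 2-fluorobenzoic acid (40 mol %), CHCl3, 0 °C to rt
Reagents that add atoms: none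
Why: Proposed new method: the primary amine condenses with 3 to an iminium ion, the keto-ester carbon of 6 (future C6, deprotonated by the quinuclidine nitrogen) adds to the terminal CH2 (C5–C6 bond), the silyloxy-enamine is protonated at C4 by the quinuclidinium N–H, and after hydrolysis the ylide carbon of 7 attacks the aldehyde and the oxaphosphetane collapses to the C2=C3 bond with loss of Ph3PO. The closest known reaction types are the amine-catalysed asymmetric Michael–Wittig [3+3] cyclohexenone annulation of this ylide class with β-substituted enals and the enantioselective protonation of enamines formed by conjugate addition to α-branched acroleins under chiral primary-amine catalysis; their combination on an α-silyloxyacrolein has not been shown. The six-membered ring is closed by the intramolecular Wittig olefination (6-exo-trig attack of the ylide carbon on the aldehyde carbon), which can only give the cis ring alkene. The C4 stereocentre should be set by catalyst-controlled face-selective protonation (the cinchona pseudo-enantiomer is chosen to give S), while the ester-bearing C6 epimerises freely and loses its ester in step 5. The step needs conjugate addition to outrun direct Wittig reaction of 6 with the aldehyde of 3 (which would give an E-dienone that cannot cyclise) and needs attack by the keto-ester carbon, not the ylide carbon; the unhindered CH2 terminus of the iminium ion, the sluggishness of the acyl-stabilised ylide and the higher acidity of the doubly activated C–H should secure both.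

Step 5
Reactants: 8 tert-butyl (5S)-2-oxo-5-[(triisopropylsilyl)oxy]cyclohex-3-ene-1-carboxylate
Product: 10 (4S)-4-[(triisopropylsilyl)oxy]cyclohex-2-en-1-one, via keto acid 9 (not isolated)
Conditions: TFA, CH2Cl2, 0 °C to rt; then toluene, 60 °C
Reagents that add atoms: none
Why: Acidolysis of the tert-butyl ester and decarboxylation of the β-keto acid through the usual cyclic transition state should remove the activating group; the triisopropylsilyl ether is acid-stable and C4 is not touched.

Step 6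
Reactants: 11 (2E)-3,7-dimethylocta-2,6-dien-1-yl acetate (geranyl acetate)
Product: 12 (2E)-5-(3,3-dimethyloxiran-2-yl)-3-methylpent-2-en-1-yl acetate
Conditions: mCPBA, NaHCO3, CH2Cl2, 0 °C
Reagents that add atoms: 3-chloroperoxybenzoic acid, OOC(=O)c1cccc(Cl)c1
Why: Prilezhaev epoxidation should occur at the electron-rich 6,7-alkene because the 2,3-alkene is deactivated by the allylic acetate; the racemic epoxide stereocentre is destroyed in step 7.

Step 7
Reactants: 12 (2E)-5-(3,3-dimethyloxiran-2-yl)-3-methylpent-2-en-1-yl acetate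
Product: 15 (2E,5E)-7-hydroxy-3,7-dimethylocta-2,5-dien-1-yl acetate, via hydroxy selenide 13 (not isolated), via selenoxide 14 (not isolated)
Conditions: (PhSe)2, NaBH4, EtOH, rt; then 30% H2O2, THF, 0 °C to rt
Reagents that add atoms: none
Why: The selenolate should open the epoxide at the secondary carbon (SN2), and selenoxide syn-elimination can only go toward C5 (C7 has no hydrogen), giving the tertiary allylic alcohol with the 5E alkene.

Step 8
Reactants: 15 (2E,5E)-7-hydroxy-3,7-dimethylocta-2,5-dien-1-yl acetate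
Product: 16 (2E,5E)-3,7-dimethyl-7-[(triethylsilyl)oxy]octa-2,5-dien-1-yl acetate
Conditions: TESOTf, 2,6-lutidine, CH2Cl2, −78 to 0 °C
Reagents that add atoms: triethylsilyl trifluoromethanesulfonate, CC[Si](CC)(CC)OS(=O)(=O)C(F)(F)F
Why: A silyl triflate with a hindered base is the standard way to silylate a tertiary alcohol, masking the only acidic proton that would interfere with the enolate steps.

Step 9
Reactants: 16 (2E,5E)-3,7-dimethyl-7-[(triethylsilyl)oxy]octa-2,5-dien-1-yl acetate
Product: 17 (2E,5E)-3,7-dimethyl-7-[(triethylsilyl)oxy]octa-2,5-dien-1-ol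
Conditions: K2CO3 (cat.), MeOH, 0 °C to rt
Reagents that add atoms: none
Why: Base-catalysed transesterification should free the primary allylic alcohol while the tertiary triethylsilyl ether survives mild carbonate.

Step 10
Reactants: 17 (2E,5E)-3,7-dimethyl-7-[(triethylsilyl)oxy]octa-2,5-dien-1-ol
Product: 18 (2E,5E)-3,7-dimethyl-7-[(triethylsilyl)oxy]octa-2,5-dienal
Conditions: MnO2, CH2Cl2, rt
Reagents that add atoms: none
Why: MnO2 oxidises allylic alcohols selectively to enals without over-oxidation and with retention of the 2E geometry.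

Step 11
Reactants: 10 (4S)-4-[(triisopropylsilyl)oxy]cyclohex-2-en-1-one; 18 (2E,5E)-3,7-dimethyl-7-[(triethylsilyl)oxy]octa-2,5-dienal
Product: 20 (4S,6R)-6-[(1R,2E,5E)-1-hydroxy-3,7-dimethyl-7-[(triethylsilyl)oxy]octa-2,5-dien-1-yl]-4-[(triisopropylsilyl)oxy]cyclohex-2-en-1-one, via boron dienolate 19 (not isolated)
Conditions: (c-C6H11)2BCl, Et3N, Et2O, −78 to 0 °C; 18, −78 to −20 °C; then MeOH, pH 7 buffer, 30% H2O2, 0 °C
Reagents that add atoms: none
Why: In this boron aldol the necessarily E-configured cyclic dienolate should react through a closed chair transition state (anti aldol) on the face trans to the pseudo-axial C4 silyloxy group, which fixes C1' as R; the C6 configuration is of no consequence because it is re-formed in step 12.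

Step 12
Reactants: 20 (4S,6R)-6-[(1R,2E,5E)-1-hydroxy-3,7-dimethyl-7-[(triethylsilyl)oxy]octa-2,5-dien-1-yl]-4-[(triisopropylsilyl)oxy]cyclohex-2-en-1-one
Product: 22 (1R,5R,9S)-1-[(1E,4E)-2,6-dimethyl-6-[(triethylsilyl)oxy]hepta-1,4-dien-1-yl]-9-[(triisopropylsilyl)oxy]-2-oxaspiro[4.5]dec-7-ene-3,6-dione, via hydroxy ester 21 (not isolated)
Conditions: LiN(iPr)2 (2.3 equiv), THF, −78 to −40 °C; BrCH2CO2Me, DMPU, −78 °C to rt
Reagents that add atoms: methyl bromoacetate, COC(=O)CBr
Why: In this aldolate-dianion (Fráter–Seebach-type) alkylation the lithium chelate of alkoxide and enolate should hold the dienyl chain on one face, so the bromo ester attacks C6 anti to the chain, which is also the face anti to the C4 silyloxy group (matched), setting the quaternary C6 as R; the lithium alkoxide then closes the γ-lactone (5-exo-trig) with loss of methoxide.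

Step 13
Reactants: 22 (1R,5R,9S)-1-[(1E,4E)-2,6-dimethyl-6-[(triethylsilyl)oxy]hepta-1,4-dien-1-yl]-9-[(triisopropylsilyl)oxy]-2-oxaspiro[4.5]dec-7-ene-3,6-dione
Product: 23 (1R,5R,9S)-9-hydroxy-1-[(1E,4E)-6-hydroxy-2,6-dimethylhepta-1,4-dien-1-yl]-2-oxaspiro[4.5]dec-7-ene-3,6-dione
Conditions: Bu4NF, AcOH, THF, 0 °C to rt
Reagents that add atoms: none
Why: Buffered fluoride should cleave both silyl ethers without ionising the tertiary allylic alcohol or opening the lactone; no stereocentre is touched.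

Step 14
Reactants: 23 (1R,5R,9S)-9-hydroxy-1-[(1E,4E)-6-hydroxy-2,6-dimethylhepta-1,4-dien-1-yl]-2-oxaspiro[4.5]dec-7-ene-3,6-dione
Product: 24 (1R,5R,9S)-1-[(1E,4E)-6-hydroxy-2,6-dimethylhepta-1,4-dien-1-yl]-3,6-dioxo-2-oxaspiro[4.5]dec-7-en-9-yl acetate
Conditions: Ac2O, pyridine, CH2Cl2, 0 °C
Reagents that add atoms: acetic anhydride, CC(=O)OC(C)=O
Why: Acylation should be selective for the secondary C4 alcohol over the hindered tertiary alcohol and proceeds with retention at C4.

**Compound list**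

1 | 2,2-dimethyl-1,3-dioxan-5-one | CC1(C)OCC(=O)CO1 | starting material
2 | 2,2-dimethyl-5-[(triisopropylsilyl)oxy]-4H-1,3-dioxine | CC1(C)OCC(O[Si](C(C)C)(C(C)C)C(C)C)=CO1 | intermediate
3 | 2-[(triisopropylsilyl)oxy]prop-2-enal | C=C(O[Si](C(C)C)(C(C)C)C(C)C)C=O | intermediate
4 | tert-butyl 4-chloro-3-oxobutanoate | CC(C)(C)OC(=O)CC(=O)CCl | starting material
5 | [4-(tert-butoxy)-2,4-dioxobutyl]triphenylphosphonium chloride | CC(C)(C)OC(=O)CC(=O)C[P+](c1ccccc1)(c1ccccc1)c1ccccc1.[Cl-] | intermediate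
6 | tert-butyl 3-oxo-4-(triphenyl-λ5-phosphanylidene)butanoate | CC(C)(C)OC(=O)CC(=O)C=P(c1ccccc1)(c1ccccc1)c1ccccc1 | intermediate
7 | tert-butyl 3-oxo-2-[(2S)-3-oxo-2-[(triisopropylsilyl)oxy]propyl]-4-(triphenyl-λ5-phosphanylidene)butanoate | CC(C)(C)OC(=O)C(C[C@H](O[Si](C(C)C)(C(C)C)C(C)C)C=O)C(=O)C=P(c1ccccc1)(c1ccccc1)c1ccccc1 | intermediate
8 | tert-butyl (5S)-2-oxo-5-[(triisopropylsilyl)oxy]cyclohex-3-ene-1-carboxylate (C1 epimers) | CC(C)(C)OC(=O)C1C[C@H](O[Si](C(C)C)(C(C)C)C(C)C)C=CC1=O | intermediate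
9 | (5S)-2-oxo-5-[(triisopropylsilyl)oxy]cyclohex-3-ene-1-carboxylic acid | OC(=O)C1C[C@H](O[Si](C(C)C)(C(C)C)C(C)C)C=CC1=O | intermediate
10 | (4S)-4-[(triisopropylsilyl)oxy]cyclohex-2-en-1-one | CC(C)[Si](C(C)C)(C(C)C)O[C@@H]1C=CC(=O)CC1 | intermediate
11 | (2E)-3,7-dimethylocta-2,6-dien-1-yl acetate (geranyl acetate) | CC(=O)OC/C=C(\C)CCC=C(C)C | starting material
12 | (2E)-5-(3,3-dimethyloxiran-2-yl)-3-methylpent-2-en-1-yl acetate (racemic) | CC(=O)OC/C=C(\C)CCC1OC1(C)C | intermediate
13 | (2E)-7-hydroxy-3,7-dimethyl-6-(phenylselanyl)oct-2-en-1-yl acetate | CC(=O)OC/C=C(\C)CCC([Se]c1ccccc1)C(C)(C)O | intermediate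
14 | (2E)-7-hydroxy-3,7-dimethyl-6-(phenylseleninyl)oct-2-en-1-yl acetate | CC(=O)OC/C=C(\C)CCC([Se](=O)c1ccccc1)C(C)(C)O | intermediate
15 | (2E,5E)-7-hydroxy-3,7-dimethylocta-2,5-dien-1-yl acetate | CC(=O)OC/C=C(\C)C/C=C/C(C)(C)O | intermediate
16 | (2E,5E)-3,7-dimethyl-7-[(triethylsilyl)oxy]octa-2,5-dien-1-yl acetate | CC(=O)OC/C=C(\C)C/C=C/C(C)(C)O[Si](CC)(CC)CC | intermediate
17 | (2E,5E)-3,7-dimethyl-7-[(triethylsilyl)oxy]octa-2,5-dien-1-ol | OC/C=C(\C)C/C=C/C(C)(C)O[Si](CC)(CC)CC | intermediate
18 | (2E,5E)-3,7-dimethyl-7-[(triethylsilyl)oxy]octa-2,5-dienal | O=C/C=C(\C)C/C=C/C(C)(C)O[Si](CC)(CC)CC | intermediate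
19 | (4S)-4-[(triisopropylsilyl)oxy]cyclohexa-1,5-dien-1-yl dicyclohexylborinate | CC(C)[Si](C(C)C)(C(C)C)O[C@@H]1C=CC(OB(C2CCCCC2)C2CCCCC2)=CC1 | intermediate
20 | (4S,6R)-6-[(1R,2E,5E)-1-hydroxy-3,7-dimethyl-7-[(triethylsilyl)oxy]octa-2,5-dien-1-yl]-4-[(triisopropylsilyl)oxy]cyclohex-2-en-1-one | O=C1C=C[C@@H](O[Si](C(C)C)(C(C)C)C(C)C)C[C@@H]1[C@H](O)/C=C(\C)C/C=C/C(C)(C)O[Si](CC)(CC)CC | intermediate
21 | methyl 2-[(1R,5S)-1-[(1R,2E,5E)-1-hydroxy-3,7-dimethyl-7-[(triethylsilyl)oxy]octa-2,5-dien-1-yl]-2-oxo-5-[(triisopropylsilyl)oxy]cyclohex-3-en-1-yl]acetate | CC(C)[Si](C(C)C)(C(C)C)O[C@@H]1C=CC(=O)[C@](CC(=O)OC)([C@H](O)/C=C(\C)C/C=C/C(C)(C)O[Si](CC)(CC)CC)C1 | intermediate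
22 | (1R,5R,9S)-1-[(1E,4E)-2,6-dimethyl-6-[(triethylsilyl)oxy]hepta-1,4-dien-1-yl]-9-[(triisopropylsilyl)oxy]-2-oxaspiro[4.5]dec-7-ene-3,6-dione | CC(C)[Si](C(C)C)(C(C)C)O[C@@H]1C=CC(=O)[C@@]2(CC(=O)O[C@@H]2/C=C(\C)C/C=C/C(C)(C)O[Si](CC)(CC)CC)C1 | intermediate
23 | (1R,5R,9S)-9-hydroxy-1-[(1E,4E)-6-hydroxy-2,6-dimethylhepta-1,4-dien-1-yl]-2-oxaspiro[4.5]dec-7-ene-3,6-dione | O[C@@H]1C=CC(=O)[C@@]2(CC(=O)O[C@@H]2/C=C(\C)C/C=C/C(C)(C)O)C1 | intermediate
24 | (1R,5R,9S)-1-[(1E,4E)-6-hydroxy-2,6-dimethylhepta-1,4-dien-1-yl]-3,6-dioxo-2-oxaspiro[4.5]dec-7-en-9-yl acetate | CC(=O)O[C@@H]1C=CC(=O)[C@@]2(CC(=O)O[C@@H]2/C=C(\C)C/C=C/C(C)(C)O)C1 | target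

**Summary**

Total step count: 14. Longest linear sequence: 9 steps (11 to 24, steps 6–14).

Steps most likely to fail:

1. Step 4 (proposed new method). The enamine may be protonated with poor face selectivity, the α-silyloxy aldehyde may epimerise before ring closure, or direct Wittig reaction may outrun conjugate addition. The fallback uses known chemistry, sets out from 3 and 6 and returns at 10. Sodium hydride-mediated Michael–Wittig annulation of 6 with 3 in THF should give racemic tert-butyl 2-oxo-5-[(triisopropylsilyl)oxy]cyclohex-3-ene-1-carboxylate F1. TFA and then warming should give racemic 4-[(triisopropylsilyl)oxy]cyclohex-2-en-1-one F2. Buffered Bu4NF should give racemic 4-hydroxycyclohex-2-en-1-one F3. Lipase-catalysed acetylation (Amano lipase PS, vinyl acetate) then resolves it: the R enantiomer is expected to be acetylated to (R)-4-oxocyclohex-2-en-1-yl acetate F5, leaving (S)-4-hydroxycyclohex-2-en-1-one F4, which is silylated (TIPSOTf, 2,6-lutidine) to 10.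

2. Step 12. The lithium aldolate may undergo retro-aldol cleavage before or during the second deprotonation, or the alkoxide may be acylated by the bromo ester and then alkylate intramolecularly without face control. The fallback sets out from 20 and returns at 23, replacing chelate control by ring control on a protected substrate. The C1' hydroxyl is silylated (TESOTf, 2,6-lutidine) to (4S,6R)-6-[(1R,2E,5E)-3,7-dimethyl-1,7-bis[(triethylsilyl)oxy]octa-2,5-dien-1-yl]-4-[(triisopropylsilyl)oxy]cyclohex-2-en-1-one F6. Its mono-enolate (LiN(SiMe3)2, THF/DMPU) is alkylated with methyl bromoacetate on the face anti to the C4 silyloxy group to give methyl 2-[(1R,5S)-1-[(1R,2E,5E)-3,7-dimethyl-1,7-bis[(triethylsilyl)oxy]octa-2,5-dien-1-yl]-2-oxo-5-[(triisopropylsilyl)oxy]cyclohex-3-en-1-yl]acetate F7. Bu4NF/AcOH then removes all three silyl groups and the freed C1' hydroxyl closes the lactone, giving 23.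

3. Step 11. The remote C4 silyl ether may discriminate the enolate faces poorly, so that C1' epimers form. The fallback sets out from 10 and returns at 20, moving control of C1' from the substrate to a catalyst. The kinetic lithium dienolate of 10 (LiN(iPr)2, Me3SiCl) is trapped as trimethyl{[(4S)-4-[(triisopropylsilyl)oxy]cyclohexa-1,5-dien-1-yl]oxy}silane F8. A Mukaiyama aldol addition to 18 is then run with SiCl4 activated by a chiral bisphosphoramide Lewis base (iPr2NEt, CH2Cl2, −78 °C; open transition state, anti-selective for cyclic enol ethers). The catalyst fixes the aldehyde face and hence C1' independently of the ring, and C6 is re-formed in step 12 in any case.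

Further compounds
F1 | step 4 | racemic tert-butyl 2-oxo-5-[(triisopropylsilyl)oxy]cyclohex-3-ene-1-carboxylate | CC(C)(C)OC(=O)C1CC(O[Si](C(C)C)(C(C)C)C(C)C)C=CC1=O
F2 | step 4 | racemic 4-[(triisopropylsilyl)oxy]cyclohex-2-en-1-one | CC(C)[Si](C(C)C)(C(C)C)OC1C=CC(=O)CC1
F3 | step 4 | racemic 4-hydroxycyclohex-2-en-1-one | OC1C=CC(=O)CC1
F4 | step 4 | (S)-4-hydroxycyclohex-2-en-1-one | O[C@@H]1C=CC(=O)CC1
F5 | step 4 | (R)-4-oxocyclohex-2-en-1-yl acetate | CC(=O)O[C@H]1C=CC(=O)CC1
F6 | step 12 | (4S,6R)-6-[(1R,2E,5E)-3,7-dimethyl-1,7-bis[(triethylsilyl)oxy]octa-2,5-dien-1-yl]-4-[(triisopropylsilyl)oxy]cyclohex-2-en-1-one | O=C1C=C[C@@H](O[Si](C(C)C)(C(C)C)C(C)C)C[C@@H]1[C@H](O[Si](CC)(CC)CC)/C=C(\C)C/C=C/C(C)(C)O[Si](CC)(CC)CC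
F7 | step 12 | methyl 2-[(1R,5S)-1-[(1R,2E,5E)-3,7-dimethyl-1,7-bis[(triethylsilyl)oxy]octa-2,5-dien-1-yl]-2-oxo-5-[(triisopropylsilyl)oxy]cyclohex-3-en-1-yl]acetate | CC(C)[Si](C(C)C)(C(C)C)O[C@@H]1C=CC(=O)[C@](CC(=O)OC)([C@H](O[Si](CC)(CC)CC)/C=C(\C)C/C=C/C(C)(C)O[Si](CC)(CC)CC)C1
F8 | step 11 | trimethyl{[(4S)-4-[(triisopropylsilyl)oxy]cyclohexa-1,5-dien-1-yl]oxy}silane | CC(C)[Si](C(C)C)(C(C)C)O[C@@H]1C=CC(O[Si](C)(C)C)=CC1
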